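## Retrosynthetic overview

1. Ring A is closed last through the C3–C4 bond: a tertiary α-keto radical at C4 cyclises 6-endo onto a Z trisubstituted alkene, setting C3 (axial sec-butyl) and the C4 quaternary centre on a preformed ring B.
2. After ring closure the C1 carbinol is oxidised to the ketone and C2 is hydroxylated through the only possible enolate.
3. The cyclisation precursor comes from a bicyclic γ-lactone aldehyde: CrCl2/NiCl2 coupling with a Z vinyl iodide makes C1–C2, and acetylide opening of the lactone followed by methanol addition makes the β-methoxy enone.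
4. Ring B is made first by an amine-catalysed Michael/aldol annulation of a keto acetal with (E)-pent-3-en-2-one (C4a–C5 and C8–C8a), then MeMgBr at C7.
5. Building blocks: 1,1-dimethoxypropan-2-one, methyl 2-bromopropanoate, (E)-pent-3-en-2-one and (S)-2-methylbutan-1-ol.

Assumption: locants C1–C8a are those of the target decalin (C1 ring ketone, C2 C(OH)CH3, C3 CH–sec-butyl, C4 quaternary carbon with the acyl group, C4a/C8a ring fusion, C5 CHCH3, C7 C(OH)CH3); centres drawn without configuration are epimer mixtures that are made planar later; the quinine-derived amine in step 2 is taken to give 5R, otherwise its quinidine-derived pseudo-enantiomer is used.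

## Route

Step 1
Reactants: 1 1,1-dimethoxypropan-2-one; 2 methyl 2-bromopropanoate (racemic)
Product: 3 methyl 5,5-dimethoxy-2-methyl-4-oxopentanoate (racemic)
Conditions: LiN(iPr)2, THF, −78 °C; then 2, DMPU, −78 → 0 °C
Reagents that add atoms: none
Why: The kinetic lithium enolate of 1 forms only on the methyl side and displaces bromide from the α-bromo ester (SN2 enolate alkylation) to give the 1,4-dicarbonyl compound, whose stereocentre is made planar later, so racemic 2 suffices.

Step 2
Reactants: 3 methyl 5,5-dimethoxy-2-methyl-4-oxopentanoate; 4 (E)-pent-3-en-2-one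
Product: 6 methyl 2-[(1R,2R,6R)-2-(dimethoxymethyl)-2-hydroxy-6-methyl-4-oxocyclohexyl]propanoate (side-chain epimers), via Michael adduct 5 (not isolated)
Conditions: 9-amino-9-deoxy-epi-quinine (20 mol %), PhCO2H (40 mol %), toluene, 25 °C, 72 h
Reagents that add atoms: none
Why: Proposed new method: the primary amine forms the enamine of 3 on its CH2 side and the iminium ion of 4, so a catalyst-controlled Michael addition sets C5 (R), C4a equilibrates through the enamine, and the reversible intramolecular aldol of the methyl ketone onto the acetal-activated ketone closes ring B through a chair with the C5 methyl, the C4a side chain and the dimethoxymethyl group equatorial and the C8a hydroxyl axial; the closest known reactions are amine-catalysed Robinson-type Michael/aldol annulations stopped at the ketol and enamine reactions of methylglyoxal dimethyl acetal.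

Step 3
Reactants: 6 methyl 2-[(1R,2R,6R)-2-(dimethoxymethyl)-2-hydroxy-6-methyl-4-oxocyclohexyl]propanoate
Product: 8 (3aR,4R,6R,7aR)-7a-(dimethoxymethyl)-6-hydroxy-3,4,6-trimethylhexahydro-1-benzofuran-2(3H)-one (C3 epimers), via diol ester 7 (not isolated)
Conditions: MeMgBr (3 equiv), THF, −78 °C; NH4Cl (aq); then TsOH·H2O (5 mol %), CH2Cl2, 25 °C
Reagents that add atoms: methylmagnesium bromide, C[Mg]Br
Why: Grignard addition to the ketone (much faster than to the ester at −78 °C) occurs from the equatorial side because the axial C8a alkoxide blocks and chelates the axial face, giving the axial C7 alcohol cis to the C8a hydroxyl, and acid then closes the cis-fused γ-lactone from the C8a hydroxyl and the ester (lactonisation).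

Step 4
Reactants: 8 (3aR,4R,6R,7aR)-7a-(dimethoxymethyl)-6-hydroxy-3,4,6-trimethylhexahydro-1-benzofuran-2(3H)-one
Product: 9 (3aR,4R,6R,7aR)-6-hydroxy-3,4,6-trimethyl-2-oxooctahydro-1-benzofuran-7a-carbaldehyde (C3 epimers)
Conditions: 2 M HCl (aq), THF, 40 °C
Reagents that add atoms: water, O
Why: Acid-catalysed acetal hydrolysis frees the non-enolisable aldehyde (future C1) while the γ-lactone and the tertiary alcohol survive dilute aqueous acid.

Step 5
Reactants: 10 (S)-2-methylbutan-1-ol
Product: 11 (S)-2-methylbutanal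
Conditions: TEMPO (2,2,6,6-tetramethylpiperidin-1-oxyl, 10 mol %), PhI(OAc)2, CH2Cl2, 25 °C; used as solution
Reagents that add atoms: none
Why: The oxoammonium (TEMPO) oxidation stops at the aldehyde under non-basic conditions, so the chiral-pool stereocentre that becomes the sec-butyl centre is not epimerised.

Step 6
Reactants: 11 (S)-2-methylbutanal
Product: 12 (2Z,4S)-2-iodo-4-methylhex-2-ene
Conditions: EtPPh3I, n-BuLi, THF, 25 °C; I2, −78 °C; NaN(SiMe3)2, −20 °C; then 11, −78 → 25 °C
Reagents that add atoms: ethyltriphenylphosphonium iodide, CC[P+](c1ccccc1)(c1ccccc1)c1ccccc1.[I-]; iodine, II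
Why: Stork–Zhao-type Wittig olefination with the α-iodo ylide is Z-selective (iodine cis to the sec-butyl group) and runs cold enough to leave the α-stereocentre intact.

Step 7
Reactants: 9 (3aR,4R,6R,7aR)-6-hydroxy-3,4,6-trimethyl-2-oxooctahydro-1-benzofuran-7a-carbaldehyde; 12 (2Z,4S)-2-iodo-4-methylhex-2-ene
Product: 13 (3aR,4R,6R,7aR)-6-hydroxy-7a-[(2Z,4S)-1-hydroxy-2,4-dimethylhex-2-en-1-yl]-3,4,6-trimethylhexahydro-1-benzofuran-2(3H)-one (epimers at C3 and at the carbinol)
Conditions: CrCl2 (6 equiv), NiCl2 (2 mol %), DMF, 25 °C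
Reagents that add atoms: none
Why: Nozaki–Hiyama–Kishi coupling adds the alkenylchromium species to the aldehyde only, tolerating lactone and free hydroxyl and retaining the Z geometry, and the new carbinol centre (future C1) is oxidised later, so its configuration does not matter.

Step 8
Reactants: 13 (3aR,4R,6R,7aR)-6-hydroxy-7a-[(2Z,4S)-1-hydroxy-2,4-dimethylhex-2-en-1-yl]-3,4,6-trimethylhexahydro-1-benzofuran-2(3H)-one
Product: 15 (1E)-4-[(1R,2R,4R,6R)-2,4-dihydroxy-2-[(2Z,4S)-1-hydroxy-2,4-dimethylhex-2-en-1-yl]-4,6-dimethylcyclohexyl]-1-methoxypent-1-en-3-one (epimers at C4 of the pentenone and at the carbinol), via ynone 14 (not isolated)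
Conditions: HC≡CMgBr (5 equiv), THF, −78 → 0 °C; then MeOH, K2CO3 (20 mol %), 25 °C
Reagents that add atoms: ethynylmagnesium bromide, C#C[Mg]Br; methanol, CO
Why: The acetylide adds once to the lactone because the magnesium lactolate is stable, which unmasks the ynone and the C8a hydroxyl, and base-catalysed conjugate addition of methanol then gives the thermodynamically favoured E β-methoxy enone.

Step 9
Reactants: 15 (1E)-4-[(1R,2R,4R,6R)-2,4-dihydroxy-2-[(2Z,4S)-1-hydroxy-2,4-dimethylhex-2-en-1-yl]-4,6-dimethylcyclohexyl]-1-methoxypent-1-en-3-one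
Product: 16 (1E)-4-bromo-4-[(1S,2R,4R,6R)-2,4-dihydroxy-2-[(2Z,4S)-1-hydroxy-2,4-dimethylhex-2-en-1-yl]-4,6-dimethylcyclohexyl]-1-methoxypent-1-en-3-one (epimers at the C–Br carbon and at the carbinol)
Conditions: LiN(iPr)2 (4.5 equiv), THF, −78 → −40 °C; CBr4, −78 °C
Reagents that add atoms: carbon tetrabromide, BrC(Br)(Br)Br
Why: After the three hydroxyls are deprotonated, the only enolisable C–H is the tertiary α' position of the vinylogous ester, and its lithium enolate is brominated by CBr4 (enolate halogenation) with no stereochemical requirement because this carbon becomes a planar radical.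

Step 10
Reactants: 16 (1E)-4-bromo-4-[(1S,2R,4R,6R)-2,4-dihydroxy-2-[(2Z,4S)-1-hydroxy-2,4-dimethylhex-2-en-1-yl]-4,6-dimethylcyclohexyl]-1-methoxypent-1-en-3-one
Product: 17 (2E)-1-[(3S,4S,4aR,5R,7R,8aR)-3-[(2S)-butan-2-yl]-1,7,8a-trihydroxy-2,4,5,7-tetramethyldecahydronaphthalen-4-yl]-3-methoxyprop-2-en-1-one (target locants; epimers at C1 and C2)
Conditions: Bu3SnH (1.3 equiv, syringe pump, 8 h), AIBN (2,2'-azobis(2-methylpropionitrile), 20 mol %), PhH (0.005 M), 80 °C
Reagents that add atoms: none
Why: Key step, a reductive 6-endo-trig radical cyclisation in which the electrophilic tertiary α-keto radical at C4 attacks the less substituted alkene carbon (C3) through a chair on the trans-diequatorial ring B template, the Z geometry (sec-butyl cis to C1) forcing the sec-butyl group axial at C3, A(1,3) strain in the planar radical (H4a eclipsing the acyl group) placing methyl axial and acyl equatorial at C4, and Bu3SnH reducing the resulting tertiary C2 radical.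

Step 11
Reactants: 17 (2E)-1-[(3S,4S,4aR,5R,7R,8aR)-3-[(2S)-butan-2-yl]-1,7,8a-trihydroxy-2,4,5,7-tetramethyldecahydronaphthalen-4-yl]-3-methoxyprop-2-en-1-one
Product: 18 (3S,4S,4aR,5R,7R,8aR)-3-[(2S)-butan-2-yl]-7,8a-dihydroxy-4-[(2E)-3-methoxyprop-2-enoyl]-2,4,5,7-tetramethyloctahydronaphthalen-1(2H)-one (C2 epimers)
Conditions: Dess–Martin periodinane, CH2Cl2, 0 → 25 °C
Reagents that add atoms: none
Why: Dess–Martin oxidation converts the only secondary alcohol into the C1 ketone and cannot touch the two tertiary alcohols or the vinylogous ester.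

Step 12
Reactants: 18 (3S,4S,4aR,5R,7R,8aR)-3-[(2S)-butan-2-yl]-7,8a-dihydroxy-4-[(2E)-3-methoxyprop-2-enoyl]-2,4,5,7-tetramethyloctahydronaphthalen-1(2H)-one
Product: 19 (2S,3R,4S,4aR,5R,7R,8aR)-3-[(2S)-butan-2-yl]-2,7,8a-trihydroxy-4-[(2E)-3-methoxyprop-2-enoyl]-2,4,5,7-tetramethyloctahydronaphthalen-1(2H)-one (target)
Conditions: KN(SiMe3)2 (4 equiv), THF, −78 °C; 2-(phenylsulfonyl)-3-phenyloxaziridine, −78 °C; NH4Cl (aq)
Reagents that add atoms: 2-(phenylsulfonyl)-3-phenyloxaziridine, O=S(=O)(N1OC1c1ccccc1)c1ccccc1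
Why: The C1 ketone can enolise only towards C2 (C8a is quaternary), and Davis α-hydroxylation of the potassium enolate takes the axial trajectory on the face opposite the axial sec-butyl group on the neighbouring C3, giving the axial C2 hydroxyl and equatorial methyl.

## Compound list

1 | 1,1-dimethoxypropan-2-one | CC(=O)C(OC)OC | starting material
2 | methyl 2-bromopropanoate (racemic) | COC(=O)C(C)Br | starting material
3 | methyl 5,5-dimethoxy-2-methyl-4-oxopentanoate (racemic) | COC(=O)C(C)CC(=O)C(OC)OC | intermediate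
4 | (E)-pent-3-en-2-one | C/C=C/C(C)=O | starting material
5 | methyl (4R)-3-(2,2-dimethoxyacetyl)-2,4-dimethyl-6-oxoheptanoate (epimers at C2 and C3) | COC(=O)C(C)C([C@H](C)CC(C)=O)C(=O)C(OC)OC | intermediate (not isolated)
6 | methyl 2-[(1R,2R,6R)-2-(dimethoxymethyl)-2-hydroxy-6-methyl-4-oxocyclohexyl]propanoate (side-chain epimers) | COC(=O)C(C)[C@H]1[C@H](C)CC(=O)C[C@]1(O)C(OC)OC | intermediate
7 | methyl 2-[(1R,2R,4R,6R)-2-(dimethoxymethyl)-2,4-dihydroxy-4,6-dimethylcyclohexyl]propanoate (side-chain epimers) | COC(=O)C(C)[C@H]1[C@H](C)C[C@@](C)(O)C[C@]1(O)C(OC)OC | intermediate (not isolated)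
8 | (3aR,4R,6R,7aR)-7a-(dimethoxymethyl)-6-hydroxy-3,4,6-trimethylhexahydro-1-benzofuran-2(3H)-one (C3 epimers) | CC1C(=O)O[C@]2(C(OC)OC)C[C@](C)(O)C[C@@H](C)[C@H]12 | intermediate
9 | (3aR,4R,6R,7aR)-6-hydroxy-3,4,6-trimethyl-2-oxooctahydro-1-benzofuran-7a-carbaldehyde (C3 epimers) | CC1C(=O)O[C@]2(C=O)C[C@](C)(O)C[C@@H](C)[C@H]12 | intermediate
10 | (S)-2-methylbutan-1-ol | CC[C@H](C)CO | starting material
11 | (S)-2-methylbutanal | CC[C@H](C)C=O | intermediate
12 | (2Z,4S)-2-iodo-4-methylhex-2-ene | CC[C@H](C)/C=C(/C)I | intermediate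
13 | (3aR,4R,6R,7aR)-6-hydroxy-7a-[(2Z,4S)-1-hydroxy-2,4-dimethylhex-2-en-1-yl]-3,4,6-trimethylhexahydro-1-benzofuran-2(3H)-one (epimers at C3 and carbinol) | CC1C(=O)O[C@]2(C(O)/C(C)=C\[C@@H](C)CC)C[C@](C)(O)C[C@@H](C)[C@H]12 | intermediate
14 | 4-[(1R,2R,4R,6R)-2,4-dihydroxy-2-[(2Z,4S)-1-hydroxy-2,4-dimethylhex-2-en-1-yl]-4,6-dimethylcyclohexyl]pent-1-yn-3-one (epimers at C4 and carbinol) | C#CC(=O)C(C)[C@H]1[C@H](C)C[C@@](C)(O)C[C@]1(O)C(O)/C(C)=C\[C@@H](C)CC | intermediate (not isolated)
15 | (1E)-4-[(1R,2R,4R,6R)-2,4-dihydroxy-2-[(2Z,4S)-1-hydroxy-2,4-dimethylhex-2-en-1-yl]-4,6-dimethylcyclohexyl]-1-methoxypent-1-en-3-one (epimers at C4 and carbinol) | CO/C=C/C(=O)C(C)[C@H]1[C@H](C)C[C@@](C)(O)C[C@]1(O)C(O)/C(C)=C\[C@@H](C)CC | intermediate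
16 | (1E)-4-bromo-4-[(1S,2R,4R,6R)-2,4-dihydroxy-2-[(2Z,4S)-1-hydroxy-2,4-dimethylhex-2-en-1-yl]-4,6-dimethylcyclohexyl]-1-methoxypent-1-en-3-one (epimers at C–Br and carbinol) | CO/C=C/C(=O)C(C)(Br)[C@H]1[C@H](C)C[C@@](C)(O)C[C@]1(O)C(O)/C(C)=C\[C@@H](C)CC | intermediate
17 | (2E)-1-[(3S,4S,4aR,5R,7R,8aR)-3-[(2S)-butan-2-yl]-1,7,8a-trihydroxy-2,4,5,7-tetramethyldecahydronaphthalen-4-yl]-3-methoxyprop-2-en-1-one (target locants; epimers at C1 and C2) | CC[C@H](C)[C@@H]1[C@](C)(C(=O)/C=C/OC)[C@H]2[C@H](C)C[C@@](C)(O)C[C@]2(O)C(O)C1C | intermediate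
18 | (3S,4S,4aR,5R,7R,8aR)-3-[(2S)-butan-2-yl]-7,8a-dihydroxy-4-[(2E)-3-methoxyprop-2-enoyl]-2,4,5,7-tetramethyloctahydronaphthalen-1(2H)-one (C2 epimers) | CC[C@H](C)[C@@H]1[C@](C)(C(=O)/C=C/OC)[C@H]2[C@H](C)C[C@@](C)(O)C[C@]2(O)C(=O)C1C | intermediate
19 | (2S,3R,4S,4aR,5R,7R,8aR)-3-[(2S)-butan-2-yl]-2,7,8a-trihydroxy-4-[(2E)-3-methoxyprop-2-enoyl]-2,4,5,7-tetramethyloctahydronaphthalen-1(2H)-one | CC[C@H](C)[C@@H]1[C@](C)(C(=O)/C=C/OC)[C@H]2[C@H](C)C[C@@](C)(O)C[C@]2(O)C(=O)[C@@]1(C)O | target

## Step count and risks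

Total step count: 12. Longest linear sequence: 10 steps (steps 1–4 and 7–12); the vinyl iodide branch is 2 steps (steps 5 and 6).

The three steps most likely to fail are step 10, step 2 and step 12.

Step 10 must join a quaternary and a branched tertiary carbon, so simple reduction of the radical or 1,5-hydrogen transfer from the carbinol C–H may win. The fallback is a polar ring closure that sets out from 15. MnO2 oxidises the allylic carbinol to the Z enone (1E)-4-[(1R,2R,4R,6R)-2-[(2Z,4S)-2,4-dimethylhex-2-enoyl]-2,4-dihydroxy-4,6-dimethylcyclohexyl]-1-methoxypent-1-en-3-one F2. LiN(SiMe3)2 in THF at −78 °C then closes ring A by intramolecular Michael addition of the C4 enolate through the same chair. This comes back to the route at 18, with 16 and 17 skipped. It is kept in reserve because the base can isomerise the Z enone or deprotonate its γ position, which would scramble C3 and the sec-butyl centre.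

Step 2 needs both enamine formation from a hindered keto acetal and useful facial control at C5, and dehydration of the ketol or retro-aldol can compete. The fallback sets out from 3. TMSOTf/Et3N gives the silyl enol ether methyl (3Z)-5,5-dimethoxy-2-methyl-4-(trimethylsilyloxy)pent-3-enoate F1. A Mukaiyama–Michael addition to 4 under a chiral oxazaborolidinium triflimide (B-o-tolyl oxazaborolidine from (S)-diphenylprolinol, activated with HNTf2) gives the open-chain adduct 5, now isolated. Pyrrolidinium acetate closes it by aldol reaction, coming back at 6.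

Step 12 can fail on facial selectivity, because the desired axial face carries the syn-axial C4 methyl and C8a oxygen, or on the base sensitivity of the α-ketol. The fallback sets out from 18. TMSOTf/Et3N gives the tris(trimethylsilyl) compound F3 (C1–C2 silyl enol ether, C7 and C8a silyl ethers, other centres as in 18). Dimethyldioxirane epoxidises the enol ether on the face away from the axial sec-butyl group, and HF·pyridine releases 19 (Rubottom oxidation), coming back at 19.

Further compounds

F1 | step 2 | methyl (3Z)-5,5-dimethoxy-2-methyl-4-(trimethylsilyloxy)pent-3-enoate | COC(=O)C(C)/C=C(\O[Si](C)(C)C)C(OC)OC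
F2 | step 10 | (1E)-4-[(1R,2R,4R,6R)-2-[(2Z,4S)-2,4-dimethylhex-2-enoyl]-2,4-dihydroxy-4,6-dimethylcyclohexyl]-1-methoxypent-1-en-3-one (C4 epimers) | CO/C=C/C(=O)C(C)[C@H]1[C@H](C)C[C@@](C)(O)C[C@]1(O)C(=O)/C(C)=C\[C@@H](C)CC
F3 | step 12 | tris(trimethylsilyl) derivative of 18: C1–C2 silyl enol ether with C7 and C8a trimethylsilyl ethers | CC[C@H](C)[C@@H]1[C@](C)(C(=O)/C=C/OC)[C@H]2[C@H](C)C[C@@](C)(O[Si](C)(C)C)C[C@]2(O[Si](C)(C)C)C(O[Si](C)(C)C)=C1C
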